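## Retrosynthetic overview

1. Target 32 ⇒ alcohol 31 ⇒ silyl ether 30 ⇒ 14-membered carbocyclic allenylstannane 26 + CO2. One flask forms C12–C18, O–C10 and C11–C15, which closes the butenolide and the cyclohexene and cuts the 14-membered ring down to the 12-membered ring.
2. Enabling feature: C10–C11=C12, the three butenolide carbons shared by all three rings, can be read as an allene. On C12, the carboxylate (C18) and the C13–C14–C1 arm carrying the isopropenyl group (future C15–C17) lie on opposite faces of the C10=C11 π bond. Oxygen therefore adds to C10 anti to Pd, and the C11–Pd bond ends up cis to C13, six ring atoms from C15.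
3. 26 ⇐ anti-SN2' stannylation of the C10 mesylate of cycloalkyne 23 ⇐ ring-closing alkyne metathesis (C11≡C12) of diyne 22.
4. 22 ⇐ allylsilane 10 (from (S)-limonene, brings C1) + enal 19 (vinylogous Mukaiyama aldol sets C10 and the 7E alkene), joined by an asymmetric Hosomi–Sakurai reaction (C5–C6, sets C6).
5. Ring order: 14-membered carbocycle (step 14), then butenolide and cyclohexene together (step 18), which leaves the 12-membered ring.

Key step: step 18

Remark: locants are those of the verticillane skeleton: C1 ring CH; C2, C3 CH2; C4(=C20H2); C5 CH2; C6 CH–OAc; C7=C8(C19H3); C9 CH2; C10 CH–O; C11=C12; C13, C14 CH2; C15(CH3)2; C18 lactone C=O. The CH2Pd-bearing carbon of 29 is a transient stereocentre of no consequence and is left undefined.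

## Route

Step 1
Reactants: 1 (S)-(−)-limonene
Product: 2 (3S)-6-oxo-3-(prop-1-en-2-yl)heptanal
Conditions: O3 (1 equiv, Sudan III end point), CH2Cl2–MeOH, −78 °C; Me2S
Reagents that add atoms: ozone [O-][O+]=O
Why: Chemoselective ozonolysis: the trisubstituted ring alkene is more electron-rich than the isopropenyl group and should be cleaved first when ozone is metered against an indicator dye, while the stereocentre (future C1) is untouched.

Step 2
Reactants: 2 (3S)-6-oxo-3-(prop-1-en-2-yl)heptanal
Product: 3 (5S)-5-(2-hydroxyethyl)-6-methylhept-6-en-2-one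
Conditions: NaBH(OAc)3, toluene, 60 °C
Reagents that add atoms: none
Why: Chemoselective hydride reduction: triacetoxyborohydride is mild enough to reduce the aldehyde (future C3) and leave the methyl ketone.

Step 3
Reactants: 3 (5S)-5-(2-hydroxyethyl)-6-methylhept-6-en-2-one
Product: 4 (5S)-5-(2-iodoethyl)-6-methylhept-6-en-2-one
Conditions: I2, PPh3, imidazole, CH2Cl2, 0 °C
Reagents that add atoms: iodine II
Why: Appel-type iodination of a primary alcohol under near-neutral conditions that the ketone and the alkene tolerate.

Step 4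
Reactants: 4 (5S)-5-(2-iodoethyl)-6-methylhept-6-en-2-one; 5 (2-bromoallyl)trimethylsilane
Product: 7 (5R)-6-methyl-5-{3-[(trimethylsilyl)methyl]but-3-en-1-yl}hept-6-en-2-one, via alkylzinc iodide 6 (not isolated)
Conditions: Zn dust, LiCl, THF, 40 °C; then 5, PdCl2(dppf) (cat.), THF, 50 °C
Reagents that add atoms: none
Why: Negishi sp3–sp2 coupling: zinc inserts into the primary C–I bond without touching the ketone, and the wide-bite-angle Pd catalyst couples the alkylzinc with the vinyl bromide, which forms C3–C4 and installs the allylsilane.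

Step 5
Reactants: 7 (5R)-6-methyl-5-{3-[(trimethylsilyl)methyl]but-3-en-1-yl}hept-6-en-2-one
Product: 10 [(5S)-2-methylidene-5-(prop-1-en-2-yl)dec-8-yn-1-yl]trimethylsilane, via enol phosphate 8 (not isolated), via lithium acetylide 9 (not isolated)
Conditions: LDA, THF, −78 °C; ClP(O)(OEt)2; LDA (2.3 equiv), −78 °C → rt; MeI, DMPU, 0 °C → rt
Reagents that add atoms: iodomethane CI
Why: Kinetic deprotonation at the methyl group, O-phosphorylation and double elimination turn the methyl ketone into the terminal acetylide, whose methylation gives the methyl-capped alkyne needed for alkyne metathesis; the allylsilane and the stereocentre are inert to LDA.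

Step 6
Reactants: 11 methyl 3-methylbut-2-enoate
Product: 12 tert-butyl{[(1Z)-1-methoxy-3-methylbuta-1,3-dien-1-yl]oxy}dimethylsilane
Conditions: LDA, THF–DMPU, −78 °C; TBSCl
Reagents that add atoms: tert-butyldimethylsilyl chloride CC(C)(C)[Si](C)(C)Cl
Why: γ-Deprotonation of the senecioate and O-silylation give the extended silyl ketene acetal, the vinylogous nucleophile that delivers C9.

Step 7
Reactants: 13 but-2-yn-1-ol
Product: 14 but-2-ynal
Conditions: MnO2, CH2Cl2, rt; filtered solution used directly
Reagents that add atoms: none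
Why: MnO2 oxidises the propargylic alcohol selectively to the volatile ynal, which need not be concentrated.

Step 8
Reactants: 12 tert-butyl{[(1Z)-1-methoxy-3-methylbuta-1,3-dien-1-yl]oxy}dimethylsilane; 14 but-2-ynal
Product: 16 methyl (2E,5S)-5-hydroxy-3-methyloct-2-en-6-ynoate, via trichlorosilyl ether 15 (not isolated)
Conditions: SiCl4, chiral binaphthyl bisphosphoramide (cat.), i-Pr2NEt (cat.), CH2Cl2, −78 °C; aqueous buffer work-up
Reagents that add atoms: none
Why: Catalytic enantioselective vinylogous Mukaiyama aldol reaction: the phosphoramide-bound trichlorosilyl cation activates the non-enolisable ynal, the hindered α-carbon of 12 directs attack to the γ-carbon (C9–C10), reaction through the s-trans dienolate gives the 2E (future 7E) alkene, and the catalyst enantiomer that shields the Re face gives Si-face attack and hence 5S (the C10 carbinol).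

Step 9
Reactants: 16 methyl (2E,5S)-5-hydroxy-3-methyloct-2-en-6-ynoate
Product: 17 methyl (2E,5S)-3-methyl-5-(triethylsilyloxy)oct-2-en-6-ynoate
Conditions: TESCl, imidazole, CH2Cl2, 0 °C
Reagents that add atoms: chlorotriethylsilane CC[Si](CC)(CC)Cl
Why: Standard silylation; the labile TES group can later be removed in the presence of a TBS ether.

Step 10
Reactants: 17 methyl (2E,5S)-3-methyl-5-(triethylsilyloxy)oct-2-en-6-ynoate
Product: 18 (2E,5S)-3-methyl-5-(triethylsilyloxy)oct-2-en-6-yn-1-ol
Conditions: DIBAL-H (2.2 equiv), CH2Cl2, −78 °C; Rochelle salt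
Reagents that add atoms: none
Why: DIBAL-H reduces the enoate in the 1,2 sense to the allylic alcohol without touching the alkyne, the alkene geometry or the silyl ether.

Step 11
Reactants: 18 (2E,5S)-3-methyl-5-(triethylsilyloxy)oct-2-en-6-yn-1-ol
Product: 19 (2E,5S)-3-methyl-5-(triethylsilyloxy)oct-2-en-6-ynal
Conditions: MnO2, CH2Cl2, rt
Reagents that add atoms: none
Why: MnO2 oxidation of a primary allylic alcohol gives the enal with retention of the E geometry.

Step 12
Reactants: 10 [(5S)-2-methylidene-5-(prop-1-en-2-yl)dec-8-yn-1-yl]trimethylsilane; 19 (2E,5S)-3-methyl-5-(triethylsilyloxy)oct-2-en-6-ynal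
Product: 21 (4S,6E,8S,13R)-6-methyl-10-methylidene-13-(prop-1-en-2-yl)-4-(triethylsilyloxy)octadec-6-ene-2,16-diyn-8-ol, via trimethylsilyl ether 20 (not isolated)
Conditions: chiral binaphthyl disulfonimide (cat.), toluene, −78 °C; citric acid, MeOH, 0 °C
Reagents that add atoms: none
Why: Catalytic asymmetric Hosomi–Sakurai reaction (silylium ion paired with a chiral disulfonimide anion): the 2-substituted allylsilane attacks the enal 1,2 through its CH2= terminus (C5–C6) with transposition that creates the C4=C20 methylidene, the catalyst enantiomer that exposes the Si face sets 6S (8S in the name), and mild methanolysis removes only the TMS ether.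

Step 13
Reactants: 21 (4S,6E,8S,13R)-6-methyl-10-methylidene-13-(prop-1-en-2-yl)-4-(triethylsilyloxy)octadec-6-ene-2,16-diyn-8-ol
Product: 22 the 8-O-tert-butyldimethylsilyl ether of 21
Conditions: TBSCl, imidazole, DMF, rt
Reagents that add atoms: tert-butyldimethylsilyl chloride CC(C)(C)[Si](C)(C)Cl
Why: Silylation masks the C6 oxygen in a form that survives cuprate, butyllithium and Pd(II) and is orthogonal to TES.

Step 14
Reactants: 22 the 8-O-tert-butyldimethylsilyl ether of 21
Product: 23 (1R,6S,7E,10S)-6-(tert-butyldimethylsilyloxy)-8-methyl-4-methylidene-1-(prop-1-en-2-yl)-10-(triethylsilyloxy)cyclotetradec-7-en-11-yne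
Conditions: ArC≡Mo(OSiPh3)3 (cat.), 5 Å MS, toluene, 2 mM, rt → 60 °C
Reagents that add atoms: none
Why: Ring-closing alkyne metathesis: molybdenum alkylidyne catalysts ignore alkenes and silyl ethers, and trapping of but-2-yne by the sieves drives closure of the strain-free 14-membered ring (C11≡C12) without creating or touching a stereocentre.

Step 15
Reactants: 23 (1R,6S,7E,10S)-6-(tert-butyldimethylsilyloxy)-8-methyl-4-methylidene-1-(prop-1-en-2-yl)-10-(triethylsilyloxy)cyclotetradec-7-en-11-yne
Product: 24 (1R,6S,7E,10S)-6-(tert-butyldimethylsilyloxy)-8-methyl-4-methylidene-1-(prop-1-en-2-yl)cyclotetradec-7-en-11-yn-10-ol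
Conditions: PPTS (cat.), MeOH–CH2Cl2, 0 °C
Reagents that add atoms: none
Why: Acid-catalysed methanolysis discriminates the TES ether from the bulkier TBS ether.

Step 16
Reactants: 24 (1R,6S,7E,10S)-6-(tert-butyldimethylsilyloxy)-8-methyl-4-methylidene-1-(prop-1-en-2-yl)cyclotetradec-7-en-11-yn-10-ol
Product: 25 the 10-methanesulfonate of 24 (10S)
Conditions: MsCl, Et3N, CH2Cl2, −78 → 0 °C; used without chromatography
Reagents that add atoms: methanesulfonyl chloride CS(=O)(=O)Cl
Why: O-Sulfonylation activates the propargylic oxygen with retention at C10.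

Step 17
Reactants: 25 the 10-methanesulfonate of 24 (10S)
Product: 26 (1R,6S,7E,aR)-6-(tert-butyldimethylsilyloxy)-8-methyl-4-methylidene-1-(prop-1-en-2-yl)-12-(tributylstannyl)cyclotetradeca-7,10,11-triene
Conditions: Bu3SnH, LDA, THF, 0 °C; CuBr·SMe2, −78 °C; then 25, −78 °C
Reagents that add atoms: tributyltin hydride CCCC[SnH](CCCC)CCCC
Why: Anti-SN2' displacement of a propargylic mesylate by a stannylcuprate: tin enters at C12 anti to the leaving group, so the 10S centre is translated into the aR allene axis.

Step 18
Reactants: 26 (1R,6S,7E,aR)-6-(tert-butyldimethylsilyloxy)-8-methyl-4-methylidene-1-(prop-1-en-2-yl)-12-(tributylstannyl)cyclotetradeca-7,10,11-triene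
Product: 30 (1R,6S,7E,10R)-tricyclic butenolide with the target skeleton carrying OTBS at C6, via allenyllithium 27 (not isolated), via lithium allenoate 28 (not isolated), via alkylpalladium chloride 29 (not isolated)
Conditions: n-BuLi, THF, −78 °C; CO2 (dry gas), −78 → −40 °C; PdCl2(MeCN)2 (1.05 equiv), 2 mM, −40 °C → rt; HCO2H, Et3N (1.5 equiv each), rt
Reagents that add atoms: carbon dioxide O=C=O
Why: Proposed new method: Sn–Li exchange with retention gives 27, which takes up CO2 at its lithiated carbon (C12–C18) to give 28; Pd(II) then binds the distal C10=C11 π bond on the face turned away from the carboxylate, the carboxylate oxygen adds anti to C10 (O–C10), the resulting C11–Pd bond inserts into the isopropenyl group at its inner carbon (C11–C15), and the neopentyl-type alkylpalladium 29, which has no β-hydrogen, persists until formate converts CH2–Pd into the second methyl group. The closest known reaction types are the carboxylation of 1-lithioallenes, the Pd(II)-mediated cyclisation of 2,3-allenoic acids in which the β-palladated butenolide is intercepted by an alkene, and the reductive Heck cyclisation that builds quaternary carbons; what is new is their union in one flask and the intramolecular capture by an unactivated 1,1-disubstituted alkene. The butenolide closes by 5-endo-trig anti-oxypalladation of the allene and the cyclohexene by 6-exo-trig syn migratory insertion, and this transannular bond turns the 14-membered ring into the 12-membered ring. The only new stereocentre, C10, is fixed by the allene axis, since aR-28 with anti attack gives 10R (net inversion of the 10S carbinol); C15 becomes achiral after hydride transfer, so the face of insertion does not matter, and C1 and C6 are spectators. The step needs α- rather than γ-carboxylation (favoured by the allenic structure of the lithium species at −78 °C), preservation of the axis (short lifetime of 27 at −78 °C) and alkene selection: only the isopropenyl group reaches C11–Pd through a six-membered transition state, whereas C4=C20 would need an eight-membered one and C7=C8 a four- or five-membered one.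

Step 19
Reactants: 30 (1R,6S,7E,10R)-tricyclic butenolide with the target skeleton carrying OTBS at C6
Product: 31 (1R,6S,7E,10R)-deacetyl target (free C6 alcohol)
Conditions: HF·pyridine, THF, 0 °C → rt
Reagents that add atoms: none
Why: Fluoride-mediated desilylation under slightly acidic conditions avoids enolisation of the butenolide at C10 and leaves all alkenes in place.

Step 20
Reactants: 31 (1R,6S,7E,10R)-deacetyl target (free C6 alcohol)
Product: 32 target CNP0289913.1
Conditions: Ac2O, pyridine, DMAP (cat.), CH2Cl2, 0 °C → rt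
Reagents that add atoms: acetic anhydride CC(=O)OC(C)=O
Why: DMAP-catalysed O-acetylation proceeds with retention at C6 and gives the target.

## Compound list

1 | (S)-(−)-limonene | CC1=CC[C@H](CC1)C(C)=C | starting material
2 | (3S)-6-oxo-3-(prop-1-en-2-yl)heptanal | O=CC[C@H](CCC(C)=O)C(C)=C | intermediate
3 | (5S)-5-(2-hydroxyethyl)-6-methylhept-6-en-2-one | OCC[C@H](CCC(C)=O)C(C)=C | intermediate
4 | (5S)-5-(2-iodoethyl)-6-methylhept-6-en-2-one | ICC[C@H](CCC(C)=O)C(C)=C | intermediate
5 | (2-bromoallyl)trimethylsilane | C=C(Br)C[Si](C)(C)C | starting material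
6 | alkylzinc iodide from 4 (not isolated) | I[Zn]CC[C@H](CCC(C)=O)C(C)=C | intermediate
7 | (5R)-6-methyl-5-{3-[(trimethylsilyl)methyl]but-3-en-1-yl}hept-6-en-2-one | C[Si](C)(C)CC(=C)CC[C@H](CCC(C)=O)C(C)=C | intermediate
8 | terminal diethyl enol phosphate of 7 (not isolated) | C[Si](C)(C)CC(=C)CC[C@H](CCC(=C)OP(=O)(OCC)OCC)C(C)=C | intermediate
9 | lithium acetylide from 8 (not isolated) | C[Si](C)(C)CC(=C)CC[C@H](CCC#C[Li])C(C)=C | intermediate
10 | [(5S)-2-methylidene-5-(prop-1-en-2-yl)dec-8-yn-1-yl]trimethylsilane | C[Si](C)(C)CC(=C)CC[C@H](CCC#CC)C(C)=C | intermediate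
11 | methyl 3-methylbut-2-enoate | COC(=O)C=C(C)C | starting material
12 | tert-butyl{[(1Z)-1-methoxy-3-methylbuta-1,3-dien-1-yl]oxy}dimethylsilane | C=C(C)/C=C(\O[Si](C)(C)C(C)(C)C)OC | intermediate
13 | but-2-yn-1-ol | CC#CCO | starting material
14 | but-2-ynal | CC#CC=O | intermediate
15 | trichlorosilyl ether of 16 (not isolated) | COC(=O)/C=C(\C)C[C@H](O[Si](Cl)(Cl)Cl)C#CC | intermediate
16 | methyl (2E,5S)-5-hydroxy-3-methyloct-2-en-6-ynoate | COC(=O)/C=C(\C)C[C@H](O)C#CC | intermediate
17 | methyl (2E,5S)-3-methyl-5-(triethylsilyloxy)oct-2-en-6-ynoate | COC(=O)/C=C(\C)C[C@H](O[Si](CC)(CC)CC)C#CC | intermediate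
18 | (2E,5S)-3-methyl-5-(triethylsilyloxy)oct-2-en-6-yn-1-ol | OC/C=C(\C)C[C@H](O[Si](CC)(CC)CC)C#CC | intermediate
19 | (2E,5S)-3-methyl-5-(triethylsilyloxy)oct-2-en-6-ynal | O=C/C=C(\C)C[C@H](O[Si](CC)(CC)CC)C#CC | intermediate
20 | 8-O-trimethylsilyl ether of 21 (not isolated) | CC#CCC[C@H](C(C)=C)CCC(=C)C[C@H](O[Si](C)(C)C)/C=C(\C)C[C@H](O[Si](CC)(CC)CC)C#CC | intermediate
21 | (4S,6E,8S,13R)-6-methyl-10-methylidene-13-(prop-1-en-2-yl)-4-(triethylsilyloxy)octadec-6-ene-2,16-diyn-8-ol | CC#CCC[C@H](C(C)=C)CCC(=C)C[C@H](O)/C=C(\C)C[C@H](O[Si](CC)(CC)CC)C#CC | intermediate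
22 | 8-O-tert-butyldimethylsilyl ether of 21 | CC#CCC[C@H](C(C)=C)CCC(=C)C[C@H](O[Si](C)(C)C(C)(C)C)/C=C(\C)C[C@H](O[Si](CC)(CC)CC)C#CC | intermediate
23 | (1R,6S,7E,10S)-6-OTBS-10-OTES-8-methyl-4-methylidene-1-isopropenylcyclotetradec-7-en-11-yne | C1#C[C@@H](O[Si](CC)(CC)CC)C/C(C)=C/[C@@H](O[Si](C)(C)C(C)(C)C)CC(=C)CC[C@@H](C(C)=C)CC1 | intermediate
24 | (1R,6S,7E,10S)-propargylic alcohol from 23 | C1#C[C@@H](O)C/C(C)=C/[C@@H](O[Si](C)(C)C(C)(C)C)CC(=C)CC[C@@H](C(C)=C)CC1 | intermediate
25 | (10S)-methanesulfonate of 24 | C1#C[C@@H](OS(C)(=O)=O)C/C(C)=C/[C@@H](O[Si](C)(C)C(C)(C)C)CC(=C)CC[C@@H](C(C)=C)CC1 | intermediate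
26 | (1R,6S,7E,aR)-12-tributylstannyl cyclotetradeca-7,10,11-triene | CCCC[Sn](CCCC)(CCCC)C1=[C@]=C([H])C/C(C)=C/[C@@H](O[Si](C)(C)C(C)(C)C)CC(=C)CC[C@@H](C(C)=C)CC1 | intermediate
27 | 12-lithio allene, same spatial axis as 26 (descriptor aS because Li ranks below C; not isolated) | [Li]C1=[C@]=C([H])C/C(C)=C/[C@@H](O[Si](C)(C)C(C)(C)C)CC(=C)CC[C@@H](C(C)=C)CC1 | intermediate
28 | lithium (aR)-allene-12-carboxylate (not isolated) | [Li+].[O-]C(=O)C1=[C@]=C([H])C/C(C)=C/[C@@H](O[Si](C)(C)C(C)(C)C)CC(=C)CC[C@@H](C(C)=C)CC1 | intermediate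
29 | tricyclic neopentyl-type alkylpalladium chloride, CH2PdCl in place of one C15 methyl (not isolated) | C=C1CC[C@@H]2CCC3=C([C@@H](C/C(C)=C/[C@@H](O[Si](C)(C)C(C)(C)C)C1)OC3=O)C2(C)C[Pd]Cl | intermediate
30 | (1R,6S,7E,10R)-tricyclic butenolide, OTBS at C6 | C=C1CC[C@@H]2CCC3=C([C@@H](C/C(C)=C/[C@@H](O[Si](C)(C)C(C)(C)C)C1)OC3=O)C2(C)C | intermediate
31 | (1R,6S,7E,10R)-deacetyl target | C=C1CC[C@@H]2CCC3=C([C@@H](C/C(C)=C/[C@@H](O)C1)OC3=O)C2(C)C | intermediate
32 | CNP0289913.1, (1R,6S,7E,10R) | C=C1CC[C@@H]2CCC3=C([C@@H](C/C(C)=C/[C@@H](OC(C)=O)C1)OC3=O)C2(C)C | target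

## Step count and risks

Total step count: 20.
Longest linear sequence: 14 steps (steps 1–5 and 12–20; the branch through steps 7–11 and 12–20 is equally long).

**1. Step 18 (Proposed new method).**
- What may go wrong: erosion of the allene axis at the lithium stage; carboxylation at the γ-carbon; loss of the vinyl–palladium bond by protonolysis before insertion; re-insertion of the alkylpalladium into the butenolide alkene; alkene reduction or migration by the Pd(0)/formate left at the end.
- Fallback (known chemistry, stepwise), starting from 25. Pd(0)-catalysed hydroxycarbonylation (Pd(PPh3)4, CO 1 atm, H2O, THF) proceeds in the anti-SN2' sense and should give the (aR)-allenoic acid F1.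
- Iodolactonisation (I2, NaHCO3, MeCN) then transfers the axis to C10 and gives the β-iodobutenolide F2.
- A 6-exo reductive Heck cyclisation (Pd(OAc)2, PPh3, HCO2Na, DMF, 80 °C) closes the cyclohexene, forms the gem-dimethyl carbon and comes back to the route at 30.

**2. Step 12.**
- What may go wrong: poor facial selectivity on a β,β-disubstituted aliphatic enal; silyl scrambling with the TES ether; sluggish turnover with two large partners.
- Fallback, starting from 10 and 19. An achiral BF3·OEt2-promoted Hosomi–Sakurai reaction (CH2Cl2, −78 °C) gives the C6-epimeric alcohols F3.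
- Dess–Martin oxidation gives the cross-conjugated dienone F4.
- Corey–Bakshi–Shibata reduction ((R)-Me-oxazaborolidine, catecholborane, toluene, −78 °C; the alkenyl group acts as the large substituent) sets 6S and comes back to the route at 21.

**3. Step 8.**
- What may go wrong: insufficient enantioselectivity with a small linear ynal; partial reaction through the s-cis dienolate with loss of E geometry; loss of the volatile aldehyde.
- Fallback, starting from 12 and 14. A BF3·OEt2-mediated vinylogous aldol reaction gives the racemic hydroxy ester F5.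
- Lipase-catalysed acylation (vinyl acetate, hexane) should acylate the 5S enantiomer faster, because the propynyl group acts as the medium group and the enoate-bearing chain as the large one. This gives the (5S)-acetate F6, which is separated from the unreacted enantiomer of F5.
- Methanolysis (K2CO3, MeOH, 0 °C) comes back to the route at 16.

## Further compounds

F1 | step 18 | (1R,6S,7E,aR)-6-OTBS-8-methyl-4-methylidene-1-isopropenylcyclotetradeca-7,10,11-triene-12-carboxylic acid | OC(=O)C1=[C@]=C([H])C/C(C)=C/[C@@H](O[Si](C)(C)C(C)(C)C)CC(=C)CC[C@@H](C(C)=C)CC1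
F2 | step 18 | (1R,6S,7E,10R)-11-iodo butenolide fused to the 14-membered ring, isopropenyl still free | C=C1CC[C@@H](C(C)=C)CCC2=C(I)[C@@H](C/C(C)=C/[C@@H](O[Si](C)(C)C(C)(C)C)C1)OC2=O
F3 | step 12 | C6-epimeric mixture of 21 | CC#CCC[C@H](C(C)=C)CCC(=C)CC(O)/C=C(\C)C[C@H](O[Si](CC)(CC)CC)C#CC
F4 | step 12 | C6 ketone (dienone) from F3 | CC#CCC[C@H](C(C)=C)CCC(=C)CC(=O)/C=C(\C)C[C@H](O[Si](CC)(CC)CC)C#CC
F5 | step 8 | racemic methyl (2E)-5-hydroxy-3-methyloct-2-en-6-ynoate | COC(=O)/C=C(\C)CC(O)C#CC
F6 | step 8 | methyl (2E,5S)-5-acetoxy-3-methyloct-2-en-6-ynoate | COC(=O)/C=C(\C)C[C@H](OC(C)=O)C#CC
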